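Each asked flask stops at 90 min, and every earlier run has a reading at that time, so the question is one of equivalents.

| flask | electrophile | protonated nucleophile | gas | remark | time |
|---|---|---|---|---|---|
| teal | 0.40 M | 0.94 equiv | 14 mM (held) | run made earlier |  |
| grey | 0.40 M | 1.4 equiv | 14 mM (held) | run made earlier |  |
| red | 0.40 M | 2 equiv | 14 mM (held) | run made earlier |  |
| cedar | 0.40 M | 1.00 equiv | 14 mM (held) |  | 1.5 h |
| elm | 0.40 M | 1.50 equiv | 14 mM (held) |  | 1.5 h |
| maple | 0.40 M | 2.20 equiv | 14 mM (held) |  | 1.5 h |

| run | time / min | electrophile / % | target / % |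
|---|---|---|---|
| teal | 8.00 | 85.7 | 3.8 |
| teal | 25.0 | 63.8 | 11.2 |
| teal | 40.0 | 49.2 | 15.6 |
| teal | 60.0 | 35.9 | 19.8 |
| teal | 90.0 | 22.3 | 24.9 |
| grey | 20.0 | 62.4 | 11.3 |
| grey | 40.0 | 40.4 | 18.4 |
| grey | 50.0 | 33.1 | 21.1 |
| grey | 80.0 | 17.6 | 26.1 |
| grey | 90.0 | 14.7 | 27.4 |
| red | 8.00 | 79.3 | 6.0 |
| red | 15.0 | 64.9 | 10.0 |
| red | 25.0 | 49.0 | 15.6 |
| red | 50.0 | 26.0 | 23.2 |
| red | 90.0 | 9.3 | 28.9 |

(scatter of a reading: 0.3 percentage points)

- at the start none of the gas is in solution

* part of the electrophile that has reacted at the end, cedar
* part of the electrophile that has reacted at the end, elm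
* part of the electrophile that has reacted at the end, maple
* what raising the equivalents of protonated nucleophile from its lowest to its highest value here does to the part of the electrophile that has reacted (changes below 5 percentage points count as none) (no change / it rises / it falls)

I start with the fade: the natural log of electrophile charged over electrophile left. At the stop, teal has a fade of 1.50 and red 2.38.

Now I compare the two runs at two moments. Red over teal is 1.50 at 8.00 min and 1.59 at the stop. The comparison drifts little, so one rule can serve.

Teal and red give 0.608 for the apparent order in protonated nucleophile, the log of the fade ratio over the log of the equivalents ratio.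

Scaling teal by this order, I get a fade of 1.56 for cedar, 1.99 for elm and 2.52 for maple. So 79.0%, 86.3% and 92.0% have reacted, a rise of 13 percentage points.

The weak link is maple, which lies beyond red, on an order drawn from two runs. Grey tests it, since grey did not go into that order. The order predicts a fade of 1.91 for grey, and grey reads 1.92. Grey and red alone give an order of 0.600. Stepping from red with that order, maple comes to 91.9%. I commit to these numbers.

The forecast gives 78.9%, 86.4% and 91.9%, and says it rises. Its ground: "That is a clean power law in equivalents". It takes the same route as mine.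

Cedar reaches 78.7%, elm 86.5% and maple 92.0%. As for the part reacted, it rises, by 13 points. Cedar and maple give an order of 0.619, beside my 0.608.

    electrophile + nucleophile → acid set free + target (k = 0.00110 L mol⁻¹ s⁻¹)
    nucleophile + acid set free ⇌ protonated nucleophile, settled at all times (K = 44.0 L mol⁻¹)
    acid set free + free base ⇌ salt of the base (K = 2.60 × 10⁶ L mol⁻¹, k = 0.00360 L mol⁻¹ s⁻¹)
    electrophile + acid set free → side product (k = 0.00290 L mol⁻¹ s⁻¹)
    gas ⇌ free base, rate k5*(csat - [free base]) (kL = 0.00160 s⁻¹)

The main reason for the gap between maple and cedar is the difference in equivalents of protonated nucleophile: maple reaches 92.0%, and at cedar's equivalents 78.7%. Part of what reacts in cedar goes by the step from electrophile + acid set free to side product: without that step cedar reaches 24.3%, not 78.7%. At 0.750 h, [acid set free] is 0.0644 M in cedar and 0.106 M in maple, an order of 0.634. For cedar's recipe cut to 0.600 equiv, the order carried from teal gives 68.1%, and that flask gives 66.7%.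

The numbers in the tables are simulated with made-up constants.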